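# Proposed total synthesis of CNP0141631.2 by a three-fold Matteson homologation and copper-mediated ring C closure

**Numbering and abbreviations.** Upper flavan unit: O1, C2, C3, C4, C4a, C8a; ring A (benzo), ring B (catechol), ring C (pyran). Lower (catechin) unit: primed atoms; ring D (benzo), ring E (catechol), ring F (pyran). Acyclic intermediates keep the flavan numbers C2, C3, C4.

- ArA = 4-(benzyloxy)-2-bromophenyl (becomes ring A)
- ArB = 3,4-bis(benzyloxy)phenyl (becomes ring B)
- ArD = (2R,3S)-3,5,7-tris(benzyloxy)-2-[3,4-bis(benzyloxy)phenyl]-8-bromochroman-6-yl (protected catechin, bonded through C6')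
- B(dich) = (4S,5S)-4,5-dicyclohexyl-1,3,2-dioxaborolan-2-yl
- Bn = benzyl

Compounds: 1 (+)-catechin; 2 tetra-O-benzylcatechin; 3 penta-O-benzylcatechin; 4 its 8-bromide; 5 the 8-bromo-6-iodide; 6 1-(benzyloxy)-3-bromobenzene; 7 4-(benzyloxy)-2-bromo-1-iodobenzene; 8 (S,S)-1,2-dicyclohexylethane-1,2-diol; 9 diisopropyl (dichloromethyl)boronate; 10 (dichloromethyl)boronic ester of 8; 11 ring A Grignard reagent; 12 α-chlorobenzyl boronic ester; 13 ring D Grignard reagent; 14 C4 boronic ester; 15 dibromomethyllithium; 16 C3 α-bromo boronic ester; 17 C3 α-benzyloxy boronic ester; 18 4-bromo-1,2-bis(benzyloxy)benzene; 19 dichloromethyllithium; 20 ring B Grignard reagent; 21 C2 α-chloro boronic ester; 22 C2 boronic ester; 23 C2 alcohol; 24 protected biflavanoid; 25 target.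

## Analysis of the target

Target 25 is a biflavanoid in which an epifisetinidol-type upper unit (rings A, B, C; ring A carries only the 7-hydroxyl) is bonded from C4 to C6' of a (+)-catechin lower unit (rings D, E, F). Of its five stereocentres, C2' (R) and C3' (S) are those of natural (+)-catechin 1, while C2 (R), C3 (R) and C4 (S) form a contiguous all-cis triad on ring C, with ring B, the 3-hydroxyl and ring D on one face. This all-cis array is the contra-thermodynamic one: a C4 cation accepts an arene trans to the 3-oxygen, and a C2 benzylic cation closes to the 2,3-trans ring. In addition, catechin reacts as a nucleophile mainly at C8', not at C6'. The molecule carries seven phenols (two oxidation-prone catechols), two secondary alcohols, two cyclic benzylic ethers (C2–O1, C2'–O1') and an acid-labile doubly benzylic C4–C6' bond, so the last steps must be neutral and air-free. The strategy rests on one feature: opening ring C at O1–C8a lays out C4–C3–C2 as an open chain of a diarylmethine (rings A and D), an oxygen-bearing carbon and an aryl carbinol. Each of these carbons can enter as a one-carbon carbenoid inserted into a C–B bond, and each substituent as a nucleophile, under the control of one chiral diol on boron.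

## Retrosynthetic reasoning

**25 to 24.** The nine O–benzyl bonds and the C8'–Br bond are cut together. One protecting group type runs through the whole route, and the bromine that blocks C8' leaves in the same hydrogenolysis. The forward step must spare the cyclic benzylic C–O bonds and the C4–C6' bond.

**24 to 23.** Ring C is cut at O1–C8a, the aryl–oxygen bond. Closing here forms a bond to an sp2 carbon, so no stereocentre is made or put at risk. The all-cis problem becomes one of acyclic stereocontrol in 23. A cut at O1–C2 would need substitution at a benzylic carbon that ionises readily and would drift to 2,3-trans. A cut at C4–C6' would need a C4 cation, which gives 3,4-trans and attack at C8'. Forward, the C2 hydroxyl of 23 must displace the ring A bromide; the ring D bromide is out of intramolecular reach.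

**23 to 22.** The C2–O bond is traced back to a C2–B bond. Oxidation of a boronic ester goes with retention, so C2 can be built as a carbon–boron stereocentre.

**22 to 17, 19 and 20 (key disconnection).** The C2–C3 and C2–ring B bonds are cut. C2 comes from chlorine carbenoid 19 inserted into the C3–B bond of 17, and ring B from Grignard reagent 20. Forward, the diol on boron must fix C2 against any bias from C3 and C4, and C3 must migrate with retention.

**17 to 16, then to 14 and 15.** The C3–O and C3–C4 bonds are cut in the same way. The C3 carbon is inserted into the C4–B bond of 14 as bromine carbenoid 15, and the benzyl ether enters as an oxygen nucleophile on bromide 16 with inversion. The heavier halogen is chosen at this carbon because the crowded centre next to the diarylmethine must be substituted by an alkoxide, for which bromide is the better leaving group.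

**14 to 12 and 13; 12 to 10 and 11.** The C4–C6' and C4–C4a bonds are cut. The C4 carbon is the dichloromethyl carbon of 10, ring A comes from 11 and ring D from 13. Setting C4 on the same diol avoids any later diol exchange on a crowded boronic ester. The order (ring A first, ring D as the displacing nucleophile) is the one that gives the required C4 configuration with the (S,S)-diol. It also keeps the intermediate chloride 12 on the benzylic position that ionises less readily (ortho-bromo ring A, not the di-ortho-oxygenated ring D). The position of magnesium in 13 decides the C6' regiochemistry.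

**13 to 5, 4, 3, 2 and 1.** The C6'–I, C8'–Br and O–benzyl bonds are cut. Bromination of 3 goes to the more reactive C8', so the next halogen must go to C6'. Iodine–magnesium exchange then takes place at C6' only. C2' and C3' are bought with 1.

**11 to 7 and 6; 10 to 8 and 9; 20 to 18.** These are one-step preparations from commercial materials: para-iodination of 6, transesterification of 9 with 8, and magnesium insertion into 18.

## Alternatives that were turned down

**Alternative 1:** Ring F is cut at O1'–C2' and built last. The forward key step is an acid-mediated 6-endo opening of trans-epoxide A1 by its single free ring D phenol, with inversion at C2', giving the octa-O-benzyl compound A2.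
- For it: this is a familiar flavan-3-ol ring closure. Ring D is built with only one free phenol, so the C6'/C8' question never arises and no blocking halogen is needed. On that point it is stronger than the chosen route.
- Against it: it leaves the all-cis C2–C3–C4 triad, the real difficulty, to be solved separately before A1 can be made. It discards the two stereocentres that 1 supplies and rebuilds them by asymmetric epoxidation next to a crowded ring D. The three phloroglucinol oxygens of ring D must be differentiated. The electron-rich ring E favours an ionised C2', so inversion may leak and 5-exo closure competes.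
- Comparison: the sequence is the longest of the four. The chosen route gets the lower unit from 1 in four steps and spends its effort on the upper triad.

**Alternative 2:** C4–C4a and O1–C2 are cut. Chalcone epoxide A3 is opened by aryl borate A4, which delivers a ring A ortho carbon to C4 on the face of the departing oxygen (retention). The released phenol adds to the ketone to give lactol A5.
- For it: one operation forms the ring A–C4 bond and ring C, and the syn opening gives the 3,4-cis relation directly. Ring A enters as a simple phenol with no ortho-bromide and no metal-mediated C–O coupling, which is stronger in step economy for that ring.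
- Against it: C2 is not set. A5 must still be reduced at the lactol carbon from the correct face to give the contra-thermodynamic 2,3-cis ring, and elimination to a flavene competes. The epoxide carbon C4 bears the di-ortho-oxygenated ring D, so opening tends towards a free cation, with rearrangement and loss of retention. Asymmetric epoxidation of a chalcone with such a β-aryl group is demanding.
- Comparison: the chosen route fixes C2 before ring closure and sets all three centres with one auxiliary of known sense.

**Alternative 3:** C4–C3 and O1–C2 are cut at once. A chiral Brønsted acid dehydrates benzhydrol A6 to ortho-quinone methide A7, which adds Z-styrylboronate A8 in a hetero-Diels–Alder reaction to give the all-cis 3-borylflavan A9. Oxidation of the C3–B bond follows.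
- For it: this is the most convergent plan. Two bonds, ring C and three stereocentres form in one step, the Z geometry maps onto 2,3-cis, and the regiochemistry is electronically matched. In step count it is clearly stronger than the chosen route.
- Against it: all three centres depend on one transition state. Its endo/exo and facial selectivity must be imposed by a catalyst that can bind only the quinone methide oxygen, while the dienophile has no binding handle. Alkenylboronates are weak dienophiles. A8 can isomerise or protodeboronate under acid, which would give the 2,3-trans series. The quinone methide terminus carries the bulky ring D.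
- Comparison: the chosen route is longer, but it makes each centre in a separate auxiliary-controlled event whose sense is predictable, and each boronic ester can be purified before the next homologation.

Key step: step 10

Remark: the sense of induction is taken as the usual one for Matteson homologation with C2-symmetric diols, that is, the (S,S)-diol gives the (R)-α-halo boronic ester (chloride or bromide) and the halide is then displaced with inversion.

## Route

Step 1
Reactants: 1 (+)-catechin
Product: 2 (2R,3S)-5,7-bis(benzyloxy)-2-[3,4-bis(benzyloxy)phenyl]chroman-3-ol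
Conditions: BnBr (4.4 equiv), K2CO3, DMF, 0 °C to rt
Reagents that add atoms: benzyl bromide, BrCc1ccccc1
Why: Williamson etherification; K2CO3 deprotonates only the four phenols, so the secondary 3-hydroxyl stays free, and the mild base at low temperature should keep C2 from epimerising.

Step 2
Reactants: 2 tetra-O-benzylcatechin
Product: 3 (2R,3S)-3,5,7-tris(benzyloxy)-2-[3,4-bis(benzyloxy)phenyl]chromane
Conditions: NaH, BnBr, Bu4NI (cat.), DMF, 0 °C to rt
Reagents that add atoms: benzyl bromide, BrCc1ccccc1
Why: Williamson etherification of the secondary alkoxide; with no free phenol left, ring opening and C2 epimerisation have no pathway.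

Step 3
Reactants: 3 penta-O-benzylcatechin
Product: 4 (2R,3S)-3,5,7-tris(benzyloxy)-2-[3,4-bis(benzyloxy)phenyl]-8-bromochromane
Conditions: NBS (1.0 equiv), CH2Cl2, −78 to −20 °C
Reagents that add atoms: N-bromosuccinimide, O=C1CCC(=O)N1Br
Why: electrophilic aromatic bromination; C8' (between O1' and the 7'-benzyloxy group) is the more nucleophilic of the two free ring D positions in 5,7-di-O-alkyl flavan-3-ols, and the catechol diether ring E is far less activated.

Step 4
Reactants: 4 8-bromide
Product: 5 (2R,3S)-3,5,7-tris(benzyloxy)-2-[3,4-bis(benzyloxy)phenyl]-8-bromo-6-iodochromane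
Conditions: NIS (1.1 equiv), CF3CO2H (10 mol%), CH2Cl2/MeCN, 0 °C to rt, dark
Reagents that add atoms: N-iodosuccinimide, O=C1CCC(=O)N1I
Why: electrophilic aromatic iodination at the only free position of the phloroglucinol-type ring D (ortho, ortho and para to three oxygens), which should outpace ring E by a wide margin; the bromine forces the iodine to C6'.

Step 5
Reactants: 6 1-(benzyloxy)-3-bromobenzene
Product: 7 4-(benzyloxy)-2-bromo-1-iodobenzene
Conditions: NIS (1.05 equiv), CF3CO2H (cat.), MeCN, rt
Reagents that add atoms: N-iodosuccinimide, O=C1CCC(=O)N1I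
Why: electrophilic aromatic iodination para to the benzyloxy group, the position most activated by the ether and not flanked by two substituents.

Step 6
Reactants: 8 (1S,2S)-1,2-dicyclohexylethane-1,2-diol; 9 diisopropyl (dichloromethyl)boronate
Product: 10 (4S,5S)-4,5-dicyclohexyl-2-(dichloromethyl)-1,3,2-dioxaborolane
Conditions: THF, 4 Å molecular sieves, rt; volatiles removed in vacuo
Reagents that add atoms: none
Why: boronic ester transesterification, driven by the five-membered chelate and removal of propan-2-ol.

Step 7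
Reactants: 7 4-(benzyloxy)-2-bromo-1-iodobenzene; 10 (dichloromethyl)boronic ester; 5 8-bromo-6-iodide
Product: 14 (4S,5S)-2-[(R)-(ArA)(ArD)methyl]-4,5-dicyclohexyl-1,3,2-dioxaborolane (C4 boronic ester), via ring A Grignard reagent 11 (not isolated), via α-chlorobenzyl boronic ester 12 (not isolated), via ring D Grignard reagent 13 (not isolated)
Conditions: 7, iPrMgCl·LiCl (0.98 equiv), THF, −40 °C; 10, −78 °C; ZnCl2 (0.6 equiv), −78 °C to rt; then 13 (1.8 equiv; from 5, iPrMgCl·LiCl, THF, 0 °C), −78 °C to rt
Reagents that add atoms: none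
Why: Matteson homologation run from the (dichloromethyl)boronate side: iodine–magnesium exchange gives 11, which adds to boron of 10, and the ZnCl2-assisted 1,2-shift of ring A expels one chloride under control of the (S,S)-diol to give (R)-12. Grignard reagent 13 (iodine exchanges, the C8' bromine does not) forms a second ate complex and its C6' carbon migrates with inversion, which sets C4 (R) in 14. ZnCl2 also ties up free chloride, the agent that would epimerise the benzylic chloride 12.

Step 8
Reactants: 14 C4 boronic ester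
Product: 16 (4S,5S)-2-[(1R,2R)-1-bromo-2-(ArA)-2-(ArD)ethyl]-4,5-dicyclohexyl-1,3,2-dioxaborolane (C3 α-bromo boronic ester), via dibromomethyllithium 15 (not isolated)
Conditions: CH2Br2, lithium 2,2,6,6-tetramethylpiperidide, THF, −90 °C, 5 min; 14, −90 °C; ZnCl2 (1.5 equiv), −90 °C to rt; aqueous NH4Cl work-up, crude 16 taken on
Reagents that add atoms: dibromomethane, BrCBr
Why: Matteson homologation with the bromine carbenoid: 15 adds to boron, ZnCl2 promotes migration of C4 with retention and diol-controlled loss of one bromide, forming C3–C4 and the (R)-bromide, and it ties up the released halide that would otherwise epimerise 16. The bromide is chosen over the chloride because this crowded carbon must next be substituted by an alkoxide, and the carbenoid is preformed so that no amide base meets the acidic, doubly benzylic C4–H next to boron.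

Step 9
Reactants: 16 C3 α-bromo boronic ester
Product: 17 (4S,5S)-2-[(1S,2R)-1-(benzyloxy)-2-(ArA)-2-(ArD)ethyl]-4,5-dicyclohexyl-1,3,2-dioxaborolane (C3 α-benzyloxy boronic ester)
Conditions: BnOLi (from BnOH, nBuLi), THF, −78 °C to rt
Reagents that add atoms: benzyl alcohol, OCc1ccccc1
Why: alkoxide displacement on an α-bromo boronic ester: benzyloxide binds boron and its oxygen shifts to carbon with inversion as bromide leaves, which turns the (R)-bromide into the (S)-benzyloxy centre C3. Bromide departs at a lower temperature than chloride would, so attack at boron and the 1,2-shift should outrun deprotonation at C4 and loss of HBr.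

Step 10
Reactants: 17 C3 α-benzyloxy boronic ester; 18 4-bromo-1,2-bis(benzyloxy)benzene
Product: 22 (4S,5S)-2-[(1R,2S,3R)-2-(benzyloxy)-1-(ArB)-3-(ArA)-3-(ArD)propyl]-4,5-dicyclohexyl-1,3,2-dioxaborolane (C2 boronic ester), via dichloromethyllithium 19 (not isolated), via ring B Grignard reagent 20 (not isolated), via C2 α-chloro boronic ester 21 (not isolated)
Conditions: CH2Cl2, LiN(iPr)2, THF, −78 °C (19 formed in the presence of 17); ZnCl2, −78 °C to rt; then 20 (from 18, Mg, THF; excess over ZnCl2), −78 °C to rt
Reagents that add atoms: dichloromethane, ClCCl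
Why: LiN(iPr)2 deprotonates CH2Cl2 in the presence of 17 and carbenoid 19 is trapped at boron as a tetracoordinate ate complex. ZnCl2 binds the less hindered dioxaborolane oxygen and one of the two diastereotopic chlorides, and C3 migrates from boron to carbon anti to that chloride with retention, forming C2–C3 and the (R)-chloride 21. Grignard reagent 20 then adds to boron of 21 and ring B shifts to carbon with inversion as chloride leaves, forming the C2–aryl bond and fixing C2 in 22. The closest known reaction type is the Matteson homologation of α-benzyloxy boronic esters of C2-symmetric diols followed by Grignard displacement, as used iteratively for contiguous oxygenated stereocentres. No ring is closed in this step. The new stereocentre C2 is controlled by the (S,S)-diol on boron (reagent control), the same element and sense that set C4 and C3, with ring B now in the role the benzyloxide played at C3. The step needs the auxiliary to override 1,2-induction from C3 and C4, C3 to keep its configuration, and the β-benzyloxy group not to be lost by boron–oxygen elimination; the rigid diol, the concerted anti 1,2-shifts and the low temperature of ate formation are expected to secure this. Aryl bromides and benzyl ethers are inert to 19 and 20 at these temperatures.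

Step 11
Reactants: 22 C2 boronic ester
Product: 23 (1R,2R,3R)-2-(benzyloxy)-1-(ArB)-3-(ArA)-3-(ArD)propan-1-ol (C2 alcohol)
Conditions: NaBO3·4H2O, THF/H2O, rt
Reagents that add atoms: sodium perborate (NaBO3), [Na+].[O-]OB=O
Why: oxidation of a C–B bond by perborate: a peroxo adduct forms at boron and C2 shifts to oxygen with retention. The mild, near-neutral medium spares the aryl bromides and releases diol 8 for recovery.

Step 12
Reactants: 23 C2 alcohol
Product: 24 (2R,3R,4S)-3,7-bis(benzyloxy)-2-[3,4-bis(benzyloxy)phenyl]-4-(ArD)chromane (nona-O-benzyl 8'-bromo biflavanoid)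
Conditions: CuI (20 mol%), 1,10-phenanthroline (40 mol%), Cs2CO3, toluene, 110 °C
Reagents that add atoms: none
Why: intramolecular Ullmann-type O-arylation: the C2 alkoxide bound to monovalent copper displaces the ring A bromide and closes the six-membered ring C at O1–C8a without touching any stereocentre. The C8' bromide lies meta to the tether on ring D and cannot be reached.

Step 13
Reactants: 24 nona-O-benzyl 8'-bromo biflavanoid
Product: 25 (2R,3R,4S)-2-(3,4-dihydroxyphenyl)-4-[(2R,3S)-2-(3,4-dihydroxyphenyl)-3,5,7-trihydroxychroman-6-yl]chromane-3,7-diol (target)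
Conditions: H2 (1 atm), Pd(OH)2/C, NaOAc, THF/MeOH/H2O, rt; filtration and lyophilisation under inert gas
Reagents that add atoms: none
Why: catalytic hydrogenolysis cleaves the nine benzyl ethers and the aryl C–Br bond in one operation; NaOAc buffers the HBr formed, and the cyclic benzylic C–O bonds and the C4–C6' bond are expected to be much slower to cleave.

## Compound list

1 | (+)-catechin | O[C@H]1Cc2c(O)cc(O)cc2O[C@@H]1c1ccc(O)c(O)c1 | starting material
2 | (2R,3S)-5,7-bis(benzyloxy)-2-[3,4-bis(benzyloxy)phenyl]chroman-3-ol | O[C@H]1Cc2c(OCc3ccccc3)cc(OCc3ccccc3)cc2O[C@@H]1c1ccc(OCc2ccccc2)c(OCc2ccccc2)c1 | intermediate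
3 | (2R,3S)-3,5,7-tris(benzyloxy)-2-[3,4-bis(benzyloxy)phenyl]chromane | c1ccccc1CO[C@H]1Cc2c(OCc3ccccc3)cc(OCc3ccccc3)cc2O[C@@H]1c1ccc(OCc2ccccc2)c(OCc2ccccc2)c1 | intermediate
4 | (2R,3S)-3,5,7-tris(benzyloxy)-2-[3,4-bis(benzyloxy)phenyl]-8-bromochromane | c1ccccc1CO[C@H]1Cc2c(OCc3ccccc3)cc(OCc3ccccc3)c(Br)c2O[C@@H]1c1ccc(OCc2ccccc2)c(OCc2ccccc2)c1 | intermediate
5 | (2R,3S)-3,5,7-tris(benzyloxy)-2-[3,4-bis(benzyloxy)phenyl]-8-bromo-6-iodochromane | c1ccccc1CO[C@H]1Cc2c(OCc3ccccc3)c(I)c(OCc3ccccc3)c(Br)c2O[C@@H]1c1ccc(OCc2ccccc2)c(OCc2ccccc2)c1 | intermediate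
6 | 1-(benzyloxy)-3-bromobenzene | Brc1cccc(OCc2ccccc2)c1 | starting material
7 | 4-(benzyloxy)-2-bromo-1-iodobenzene | Ic1ccc(OCc2ccccc2)cc1Br | intermediate
8 | (1S,2S)-1,2-dicyclohexylethane-1,2-diol | O[C@@H](C1CCCCC1)[C@@H](O)C1CCCCC1 | starting material
9 | diisopropyl (dichloromethyl)boronate | CC(C)OB(OC(C)C)C(Cl)Cl | starting material
10 | (4S,5S)-4,5-dicyclohexyl-2-(dichloromethyl)-1,3,2-dioxaborolane | ClC(Cl)B1O[C@@H](C2CCCCC2)[C@H](C2CCCCC2)O1 | intermediate
11 | [4-(benzyloxy)-2-bromophenyl]magnesium chloride | Cl[Mg]c1ccc(OCc2ccccc2)cc1Br | intermediate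
12 | (4S,5S)-2-{(R)-[4-(benzyloxy)-2-bromophenyl](chloro)methyl}-4,5-dicyclohexyl-1,3,2-dioxaborolane | O1[C@@H](C2CCCCC2)[C@H](C2CCCCC2)OB1[C@@H](Cl)c1ccc(OCc2ccccc2)cc1Br | intermediate
13 | {(2R,3S)-3,5,7-tris(benzyloxy)-2-[3,4-bis(benzyloxy)phenyl]-8-bromochroman-6-yl}magnesium chloride | Cl[Mg]c1c(OCc3ccccc3)c(Br)c2c(c1OCc3ccccc3)C[C@H](OCc3ccccc3)[C@@H](c1ccc(OCc3ccccc3)c(OCc3ccccc3)c1)O2 | intermediate
14 | (4S,5S)-2-[(R)-(ArA)(ArD)methyl]-4,5-dicyclohexyl-1,3,2-dioxaborolane | O1[C@@H](C2CCCCC2)[C@H](C2CCCCC2)OB1[C@@H](c1ccc(OCc3ccccc3)cc1Br)c1c(OCc3ccccc3)c(Br)c2c(c1OCc3ccccc3)C[C@H](OCc3ccccc3)[C@@H](c1ccc(OCc3ccccc3)c(OCc3ccccc3)c1)O2 | intermediate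
15 | dibromomethyllithium | [Li]C(Br)Br | intermediate
16 | (4S,5S)-2-[(1R,2R)-1-bromo-2-(ArA)-2-(ArD)ethyl]-4,5-dicyclohexyl-1,3,2-dioxaborolane | O1[C@@H](C2CCCCC2)[C@H](C2CCCCC2)OB1[C@@H](Br)[C@@H](c1ccc(OCc3ccccc3)cc1Br)c1c(OCc3ccccc3)c(Br)c2c(c1OCc3ccccc3)C[C@H](OCc3ccccc3)[C@@H](c1ccc(OCc3ccccc3)c(OCc3ccccc3)c1)O2 | intermediate
17 | (4S,5S)-2-[(1S,2R)-1-(benzyloxy)-2-(ArA)-2-(ArD)ethyl]-4,5-dicyclohexyl-1,3,2-dioxaborolane | O1[C@@H](C2CCCCC2)[C@H](C2CCCCC2)OB1[C@H](OCc3ccccc3)[C@@H](c1ccc(OCc3ccccc3)cc1Br)c1c(OCc3ccccc3)c(Br)c2c(c1OCc3ccccc3)C[C@H](OCc3ccccc3)[C@@H](c1ccc(OCc3ccccc3)c(OCc3ccccc3)c1)O2 | intermediate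
18 | 4-bromo-1,2-bis(benzyloxy)benzene | Brc1ccc(OCc2ccccc2)c(OCc2ccccc2)c1 | starting material
19 | dichloromethyllithium | [Li]C(Cl)Cl | intermediate
20 | [3,4-bis(benzyloxy)phenyl]magnesium bromide | Br[Mg]c1ccc(OCc2ccccc2)c(OCc2ccccc2)c1 | intermediate
21 | (4S,5S)-2-[(1R,2R,3R)-2-(benzyloxy)-1-chloro-3-(ArA)-3-(ArD)propyl]-4,5-dicyclohexyl-1,3,2-dioxaborolane | O1[C@@H](C2CCCCC2)[C@H](C2CCCCC2)OB1[C@@H](Cl)[C@H](OCc3ccccc3)[C@@H](c1ccc(OCc3ccccc3)cc1Br)c1c(OCc3ccccc3)c(Br)c2c(c1OCc3ccccc3)C[C@H](OCc3ccccc3)[C@@H](c1ccc(OCc3ccccc3)c(OCc3ccccc3)c1)O2 | intermediate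
22 | (4S,5S)-2-[(1R,2S,3R)-2-(benzyloxy)-1-(ArB)-3-(ArA)-3-(ArD)propyl]-4,5-dicyclohexyl-1,3,2-dioxaborolane | O1[C@@H](C2CCCCC2)[C@H](C2CCCCC2)OB1[C@H](c1ccc(OCc3ccccc3)c(OCc3ccccc3)c1)[C@H](OCc3ccccc3)[C@@H](c1ccc(OCc3ccccc3)cc1Br)c1c(OCc3ccccc3)c(Br)c2c(c1OCc3ccccc3)C[C@H](OCc3ccccc3)[C@@H](c1ccc(OCc3ccccc3)c(OCc3ccccc3)c1)O2 | intermediate
23 | (1R,2R,3R)-2-(benzyloxy)-1-(ArB)-3-(ArA)-3-(ArD)propan-1-ol | O[C@H](c1ccc(OCc3ccccc3)c(OCc3ccccc3)c1)[C@H](OCc3ccccc3)[C@@H](c1ccc(OCc3ccccc3)cc1Br)c1c(OCc3ccccc3)c(Br)c2c(c1OCc3ccccc3)C[C@H](OCc3ccccc3)[C@@H](c1ccc(OCc3ccccc3)c(OCc3ccccc3)c1)O2 | intermediate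
24 | (2R,3R,4S)-3,7-bis(benzyloxy)-2-[3,4-bis(benzyloxy)phenyl]-4-(ArD)chromane | c3ccccc3COc1ccc2c(c1)O[C@H](c1ccc(OCc3ccccc3)c(OCc3ccccc3)c1)[C@H](OCc3ccccc3)[C@@H]2c1c(OCc3ccccc3)c(Br)c2c(c1OCc3ccccc3)C[C@H](OCc3ccccc3)[C@@H](c1ccc(OCc3ccccc3)c(OCc3ccccc3)c1)O2 | intermediate
25 | (2R,3R,4S)-2-(3,4-dihydroxyphenyl)-4-[(2R,3S)-2-(3,4-dihydroxyphenyl)-3,5,7-trihydroxychroman-6-yl]chromane-3,7-diol | Oc1ccc2c(c1)O[C@H](c1ccc(O)c(O)c1)[C@H](O)[C@@H]2c1c(O)cc2c(c1O)C[C@H](O)[C@@H](c1ccc(O)c(O)c1)O2 | target

## Step count and least certain steps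

Total: 13 steps. Longest linear sequence: 11 steps (steps 1, 2, 3, 4, 7, 8, 9, 10, 11, 12, 13).

**Step 10 (key step).** The migrating C3 carbon is crowded and carries an electron-withdrawing benzyloxy group. The ate complex may therefore rearrange slowly, so that the carbenoid decays first or the diol control weakens. The chloride of 21 may exchange and erode C2. The second ate complex may lose the β-benzyloxy group by boron–oxygen elimination. The amide base may also touch the doubly benzylic C4–H. The fallback gives up the second insertion at C2 and sets C2 by carbonyl addition. From 17, homologation with chloromethyllithium (ICH2Cl, nBuLi, THF, −78 °C) should give the methylene-extended boronic ester F1. Oxidation with NaBO3·4H2O would give the primary alcohol F2, and Dess–Martin oxidation the α-benzyloxy aldehyde F3. Addition of 20 under chelation control (MgBr2·OEt2, CH2Cl2, −78 °C) is expected to go anti to the bulky C4 substituent of the magnesium chelate and to give the 2,3-syn alcohol. That alcohol is 23, where the route is rejoined.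

**Step 7.** The benzylic chloride of 12 has a para-benzyloxy donor. It may epimerise through chloride exchange or ionisation before 13 arrives. The di-ortho-substituted Grignard reagent 13 may also be slow to form the ate complex at a crowded boron, which leaves time for that erosion. The fallback sets C4 by catalyst control in place of the auxiliary. It sets out from 5 through 13: addition of 13 to the silyl ether aldehyde F4 (from commercial 2-bromo-4-hydroxybenzaldehyde, tBuMe2SiCl, imidazole) gives the silylated benzhydrol F5. Desilylation with Bu4NF gives the phenolic benzhydrol F6, and acid-catalysed dehydration (pyridinium p-toluenesulfonate, MgSO4) gives the para-quinone methide F7. Enantioselective 1,6-borylation (CuCl, a chiral bisphosphine of the enantiomer that gives the C4 sense of 14, NaOtBu, B2pin2, MeOH, THF) gives the phenolic pinacol boronate F8. BnBr/K2CO3 gives the benzyl ether F9, and KHF2 gives the trifluoroborate F10. Me3SiCl/H2O in the presence of 8 returns to the route at 14.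

**Step 12.** The secondary copper alkoxide sits in a crowded all-cis environment. C–O bond formation may be slow, so that reduction of the C8a–Br bond or oxidation of the carbinol to the ketone takes over. The fallback leaves the copper manifold for a Buchwald–Hartwig etherification from 23 (Pd(OAc)2, 2-(di-tert-butylphosphino)-2',4',6'-triisopropylbiphenyl, Cs2CO3, toluene, 80 °C). There the bromide is activated by oxidative addition to zerovalent palladium and the ether forms by reductive elimination from a bulky phosphine complex. It returns at 24 and makes no new compound.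

**Step 13.** Bromide released at the start may slow the catalyst and leave benzyl ethers or the hindered C8'–Br bond uncleaved. Forcing the reaction risks hydrogenolysis of the cyclic benzylic C–O bonds. The free catechols may oxidise on work-up. The fallback separates the two tasks. From 24, bromine–lithium exchange (nBuLi, THF, −78 °C) and protonation with MeOH give the bromine-free nona-O-benzyl ether F11. It is then debenzylated with H2 over Pd(OH)2/C with no halide present and returns at 25.

## Further compounds

F1 | step 10 | (4S,5S)-2-[2-(benzyloxy)-3-(ArA)-3-(ArD)propyl]-4,5-dicyclohexyl-1,3,2-dioxaborolane with the C3 and C4 configurations of 17 | O1[C@@H](C2CCCCC2)[C@H](C2CCCCC2)OB1C[C@H](OCc3ccccc3)[C@@H](c1ccc(OCc3ccccc3)cc1Br)c1c(OCc3ccccc3)c(Br)c2c(c1OCc3ccccc3)C[C@H](OCc3ccccc3)[C@@H](c1ccc(OCc3ccccc3)c(OCc3ccccc3)c1)O2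
F2 | step 10 | (2R,3R)-2-(benzyloxy)-3-(ArA)-3-(ArD)propan-1-ol | OC[C@H](OCc3ccccc3)[C@@H](c1ccc(OCc3ccccc3)cc1Br)c1c(OCc3ccccc3)c(Br)c2c(c1OCc3ccccc3)C[C@H](OCc3ccccc3)[C@@H](c1ccc(OCc3ccccc3)c(OCc3ccccc3)c1)O2
F3 | step 10 | (2R,3R)-2-(benzyloxy)-3-(ArA)-3-(ArD)propanal | O=C[C@H](OCc3ccccc3)[C@@H](c1ccc(OCc3ccccc3)cc1Br)c1c(OCc3ccccc3)c(Br)c2c(c1OCc3ccccc3)C[C@H](OCc3ccccc3)[C@@H](c1ccc(OCc3ccccc3)c(OCc3ccccc3)c1)O2
F4 | step 7 | 2-bromo-4-[(tert-butyldimethylsilyl)oxy]benzaldehyde | O=Cc1ccc(O[Si](C)(C)C(C)(C)C)cc1Br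
F5 | step 7 | {2-bromo-4-[(tert-butyldimethylsilyl)oxy]phenyl}(ArD)methanol, both carbinol epimers | OC(c1ccc(O[Si](C)(C)C(C)(C)C)cc1Br)c1c(OCc3ccccc3)c(Br)c2c(c1OCc3ccccc3)C[C@H](OCc3ccccc3)[C@@H](c1ccc(OCc3ccccc3)c(OCc3ccccc3)c1)O2
F6 | step 7 | 3-bromo-4-[(ArD)(hydroxy)methyl]phenol, both carbinol epimers | OC(c1ccc(O)cc1Br)c1c(OCc3ccccc3)c(Br)c2c(c1OCc3ccccc3)C[C@H](OCc3ccccc3)[C@@H](c1ccc(OCc3ccccc3)c(OCc3ccccc3)c1)O2
F7 | step 7 | 3-bromo-4-[(ArD)methylidene]cyclohexa-2,5-dien-1-one (para-quinone methide) | O=C1C=CC(=Cc2c(OCc4ccccc4)c(Br)c3c(c2OCc4ccccc4)C[C@H](OCc4ccccc4)[C@@H](c2ccc(OCc4ccccc4)c(OCc4ccccc4)c2)O3)C(Br)=C1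
F8 | step 7 | 3-bromo-4-[(R)-(ArD)(4,4,5,5-tetramethyl-1,3,2-dioxaborolan-2-yl)methyl]phenol | CC1(C)OB(OC1(C)C)[C@@H](c1ccc(O)cc1Br)c1c(OCc3ccccc3)c(Br)c2c(c1OCc3ccccc3)C[C@H](OCc3ccccc3)[C@@H](c1ccc(OCc3ccccc3)c(OCc3ccccc3)c1)O2
F9 | step 7 | 2-[(R)-(ArA)(ArD)methyl]-4,4,5,5-tetramethyl-1,3,2-dioxaborolane | CC1(C)OB(OC1(C)C)[C@@H](c1ccc(OCc3ccccc3)cc1Br)c1c(OCc3ccccc3)c(Br)c2c(c1OCc3ccccc3)C[C@H](OCc3ccccc3)[C@@H](c1ccc(OCc3ccccc3)c(OCc3ccccc3)c1)O2
F10 | step 7 | potassium [(R)-(ArA)(ArD)methyl]trifluoroborate | [K+].F[B-](F)(F)[C@@H](c1ccc(OCc3ccccc3)cc1Br)c1c(OCc3ccccc3)c(Br)c2c(c1OCc3ccccc3)C[C@H](OCc3ccccc3)[C@@H](c1ccc(OCc3ccccc3)c(OCc3ccccc3)c1)O2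
F0 | step 12 | none | none
F11 | step 13 | (2R,3R,4S)-3,7-bis(benzyloxy)-2-[3,4-bis(benzyloxy)phenyl]-4-{(2R,3S)-3,5,7-tris(benzyloxy)-2-[3,4-bis(benzyloxy)phenyl]chroman-6-yl}chromane | c3ccccc3COc1ccc2c(c1)O[C@H](c1ccc(OCc3ccccc3)c(OCc3ccccc3)c1)[C@H](OCc3ccccc3)[C@@H]2c1c(OCc3ccccc3)cc2c(c1OCc3ccccc3)C[C@H](OCc3ccccc3)[C@@H](c1ccc(OCc3ccccc3)c(OCc3ccccc3)c1)O2
A1 | alternative 1 | protected upper unit bonded at C4 to a 2,4-bis(benzyloxy)-6-hydroxyphenyl ring D that carries a trans-{3-[3,4-bis(benzyloxy)phenyl]oxiran-2-yl}methyl group | c3ccccc3COc1ccc2c(c1)O[C@H](c1ccc(OCc3ccccc3)c(OCc3ccccc3)c1)[C@H](OCc3ccccc3)[C@@H]2c1c(OCc3ccccc3)cc(O)c(c1OCc3ccccc3)C[C@@H]1O[C@H]1c1ccc(OCc3ccccc3)c(OCc3ccccc3)c1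
A2 | alternative 1 | octa-O-benzyl target with free C3' hydroxyl | c3ccccc3COc1ccc2c(c1)O[C@H](c1ccc(OCc3ccccc3)c(OCc3ccccc3)c1)[C@H](OCc3ccccc3)[C@@H]2c1c(OCc3ccccc3)cc2c(c1OCc3ccccc3)C[C@H](O)[C@@H](c1ccc(OCc3ccccc3)c(OCc3ccccc3)c1)O2
A3 | alternative 2 | trans-2,3-epoxy-1-[3,4-bis(benzyloxy)phenyl]-3-(ArD)propan-1-one (chalcone epoxide) | O=C(c1ccc(OCc3ccccc3)c(OCc3ccccc3)c1)[C@@H]1O[C@H]1c1c(OCc3ccccc3)c(Br)c2c(c1OCc3ccccc3)C[C@H](OCc3ccccc3)[C@@H](c1ccc(OCc3ccccc3)c(OCc3ccccc3)c1)O2
A4 | alternative 2 | tris(3-benzyloxyphenyl) borate | B(Oc1cccc(OCc2ccccc2)c1)(Oc1cccc(OCc2ccccc2)c1)Oc1cccc(OCc2ccccc2)c1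
A5 | alternative 2 | 3,4-cis-2-aryl-4-arylchroman-2,3-diol (lactol) | c3ccccc3COc1ccc2c(c1)OC(O)(c1ccc(OCc3ccccc3)c(OCc3ccccc3)c1)[C@H](O)[C@@H]2c1c(OCc3ccccc3)c(Br)c2c(c1OCc3ccccc3)C[C@H](OCc3ccccc3)[C@@H](c1ccc(OCc3ccccc3)c(OCc3ccccc3)c1)O2
A6 | alternative 3 | [4-(benzyloxy)-2-hydroxyphenyl](ArD)methanol (ortho-hydroxybenzhydrol) | OC(c1ccc(OCc3ccccc3)cc1O)c1c(OCc3ccccc3)c(Br)c2c(c1OCc3ccccc3)C[C@H](OCc3ccccc3)[C@@H](c1ccc(OCc3ccccc3)c(OCc3ccccc3)c1)O2
A7 | alternative 3 | 3-(benzyloxy)-6-[(ArD)methylidene]cyclohexa-2,4-dien-1-one (ortho-quinone methide) | O=C1C=C(OCc2ccccc2)C=CC1=Cc1c(OCc3ccccc3)c(Br)c2c(c1OCc3ccccc3)C[C@H](OCc3ccccc3)[C@@H](c1ccc(OCc3ccccc3)c(OCc3ccccc3)c1)O2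
A8 | alternative 3 | (Z)-2-{2-[3,4-bis(benzyloxy)phenyl]ethenyl}-4,4,5,5-tetramethyl-1,3,2-dioxaborolane | CC1(C)OB(OC1(C)C)/C=C\c1ccc(OCc2ccccc2)c(OCc2ccccc2)c1
A9 | alternative 3 | all-cis 3-boryl-4-arylflavan | c3ccccc3COc1ccc2c(c1)O[C@H](c1ccc(OCc3ccccc3)c(OCc3ccccc3)c1)[C@H](B4OC(C)(C)C(C)(C)O4)[C@@H]2c1c(OCc3ccccc3)c(Br)c2c(c1OCc3ccccc3)C[C@H](OCc3ccccc3)[C@@H](c1ccc(OCc3ccccc3)c(OCc3ccccc3)c1)O2
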